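**Retrosynthetic overview**
1. The whole C14 bibenzyl skeleton, with both para-OH groups, is bought as bibenzyl-4,4'-diol (1); no C–C bond is made.
2. C–Br disconnection, done first: one Br ortho to each OH gives the bis(bromophenol) 2. Bromination of the finished catechol would go para to an OH, onto the wrong carbon.
3. Key disconnection, 2 × aryl C–O: the one remaining ortho C–H on each ring of 2 is oxygenated by phthaloyl peroxide (made in one step from phthaloyl chloride 3, giving 4). The bis(hydrogen phthalate) 5 formed in the flask is cleaved there to the target 6.
4. Rings: no ring of the target is formed; both benzene rings come in with 1. The only ring closed is the peroxide ring of reagent 4.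

Assumption: the SMILES holds no stereocentre and the molecule is achiral, so "single enantiomer" requires no stereocontrol. Compound 1 is taken as a catalogue compound (CAS 6052-84-2).

**Route**

Step 1
Reactants: 1 bibenzyl-4,4'-diol (4,4'-(ethane-1,2-diyl)diphenol)
Product: 2 bis(bromophenol) 4,4'-(ethane-1,2-diyl)bis(2-bromophenol)
Conditions: NBS (2.05 equiv, added over 30 min in MeOH), p-TsOH·H2O (10 mol %), MeOH, 0 °C to rt, 1 h
Reagents that add atoms: N-bromosuccinimide, O=C1CCC(=O)N1Br
Why: Electrophilic aromatic bromination (acid-catalysed NBS ortho-monobromination of a para-substituted phenol): the para position is blocked by the CH2CH2 bridge, the first bromine slows a second bromination of its own ring, and the two rings react independently, so about two equivalents put one Br ortho to each OH; no stereocentre is formed.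

Step 2
Reactants: 3 phthaloyl chloride
Product: 4 phthaloyl peroxide (2,3-benzodioxine-1,4-dione)
Conditions: 2Na2CO3·3H2O2 (1.2 equiv), CH2Cl2, rt, vigorous stirring, 3 h; filter; keep as a titrated CH2Cl2 solution (shock-sensitive solid, not taken to dryness)
Reagents that add atoms: sodium percarbonate 2Na2CO3·3H2O2 (carrier of hydrogen peroxide), [Na+].[Na+].[Na+].[Na+].[O-]C([O-])=O.[O-]C([O-])=O.OO.OO.OO
Why: Two-fold nucleophilic acyl substitution: hydrogen peroxide released from the percarbonate attacks both acid chlorides in turn and closes the six-membered cyclic diacyl peroxide while the carbonate takes up the HCl (a known preparation of this reagent); no stereocentre is formed.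

Step 3
Reactants: 2 bis(bromophenol) 4,4'-(ethane-1,2-diyl)bis(2-bromophenol); 4 phthaloyl peroxide
Product: 6 target bibenzyl 1,2-bis(3-bromo-4,5-dihydroxyphenyl)ethane, via bis(hydrogen phthalate) ester 5 (not isolated)
Conditions: 4 (2.2 equiv), CH2Cl2, 0 °C to rt, dark, N2, 12 h; Me2S (0.3 equiv, destroys excess 4); then degassed NaHCO3 (aq)/MeOH, rt, 1 h; HCl (aq) to pH 2
Reagents that add atoms: none
Why: Proposed new method: hydroxyl-directed ortho C–H oxygenation of a free phenol by a strained cyclic diacyl peroxide in a non-fluorinated solvent — the acidic ortho-bromophenol OH (pKa about 8.5, close to that of hexafluoroisopropanol) hydrogen-bonds to a peroxide carbonyl, which activates the weak O–O bond and holds it over the only free ortho carbon, that carbon attacks the proximal peroxide oxygen (SN2 at oxygen, or equivalently O-attack to an aryl perester followed by a [3,3] shift), and tautomerisation of the dienone gives the catechol mono(hydrogen phthalate) 5, whose free OH has no open ortho or para C–H left (so each ring is oxygenated once and stays at the catechol oxidation level) and whose ortho-carboxylate expels the catechol via phthalic anhydride under mild bicarbonate; the closest known reaction types are the ortho-benzoyloxylation of phenols by dibenzoyl peroxide and the hydroxylation of arenes by phthaloyl peroxide in fluorinated alcohols; no stereocentre is formed.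

**Compound list**
1 | bibenzyl-4,4'-diol, 4,4'-(ethane-1,2-diyl)diphenol | Oc1ccc(CCc2ccc(O)cc2)cc1 | starting material
2 | 4,4'-(ethane-1,2-diyl)bis(2-bromophenol) (one Br ortho to each OH) | Oc1ccc(CCc2ccc(O)c(Br)c2)cc1Br | intermediate
3 | phthaloyl chloride (benzene-1,2-dicarbonyl dichloride) | ClC(=O)c1ccccc1C(Cl)=O | starting material
4 | phthaloyl peroxide (2,3-benzodioxine-1,4-dione) | O=C1OOC(=O)c2ccccc12 | intermediate
5 | bis(hydrogen phthalate) ester, 2,2'-{ethane-1,2-diylbis[(3-bromo-2-hydroxy-5,1-phenylene)oxycarbonyl]}dibenzoic acid (each new ring oxygen carries a 2-carboxybenzoyl group; the OH para to the bridge is free) | OC(=O)c1ccccc1C(=O)Oc1cc(CCc2cc(OC(=O)c3ccccc3C(O)=O)c(O)c(Br)c2)cc(Br)c1O | intermediate (not isolated)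
6 | 1,2-bis(3-bromo-4,5-dihydroxyphenyl)ethane, 5,5'-(ethane-1,2-diyl)bis(3-bromobenzene-1,2-diol) | Oc1cc(CCc2cc(O)c(O)c(Br)c2)cc(Br)c1O | target

**Step count and risks**
Total step count: 3. Longest linear sequence: 2 (1 → 2 → 6); step 2 is a one-step side branch that makes the oxygen-transfer reagent 4.

Most likely to fail, first: step 3, the new oxygenation. The peroxide may react too slowly with a bromine-deactivated phenol outside a fluorinated alcohol. Attack at the ring carbon para to OH (the one carrying the bridge) would give a para-quinol ester instead of the catechol ester. Both rings must also react completely. The fallback uses known chemistry and sets out from 2. Magnesium-mediated ortho-formylation (MgCl2, Et3N, paraformaldehyde, THF, reflux) places a formyl group on the only free ortho position of each ring and gives 5,5'-(ethane-1,2-diyl)bis(3-bromo-2-hydroxybenzaldehyde) F1. Dakin oxidation (30 % H2O2, NaOH (aq), THF, 0 °C, N2, then HCl (aq)) turns each aldehyde into the aryl formate, 5,5'-(ethane-1,2-diyl)bis(3-bromo-2-hydroxyphenyl) diformate F2, which is hydrolysed in the same flask. The sequence comes back to the route at 6. The C–O bond is then made by aryl migration to a peroxide oxygen instead of direct C–H oxygenation, at the cost of one more step.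

Second: step 1. The two rings are brominated independently, so mono-, tri- and tetrabromides can accompany 2 and are hard to separate from it. The fallback sets out from 1 and fixes "one Br per ring" by directed ortho-metalation instead of electrophilic substitution. MOMCl and i-Pr2NEt in CH2Cl2 give 1,2-bis[4-(methoxymethoxy)phenyl]ethane F3. n-BuLi/TMEDA in THF at 0 °C lithiates once next to each OMOM group, and a quench with BrCCl2CCl2Br at −78 °C gives 1,2-bis[3-bromo-4-(methoxymethoxy)phenyl]ethane F4. HCl in MeOH at 50 °C removes the acetals, and the sequence comes back to the route at 2.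

Third: step 2. Reagent 4 is shock-sensitive, can carry phthalic anhydride or monoperoxyphthalic acid, and its titre drifts. The fallback sets out from 2 and avoids any made peroxide by using a bought oxidant that goes through the quinone oxidation level. IBX (2-iodoxybenzoic acid, 2.4 equiv) in DMF at rt oxygenates the free ortho position of each phenol to give 5,5'-(ethane-1,2-diyl)bis(3-bromocyclohexa-3,5-diene-1,2-dione) F5. This is reduced in the same flask with Na2S2O4 (aq), and the sequence comes back to the route at 6.

**Further compounds**
F1 | step 3 | 5,5'-(ethane-1,2-diyl)bis(3-bromo-2-hydroxybenzaldehyde) | O=Cc1cc(CCc2cc(C=O)c(O)c(Br)c2)cc(Br)c1O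
F2 | step 3 | 5,5'-(ethane-1,2-diyl)bis(3-bromo-2-hydroxyphenyl) diformate | O=COc1cc(CCc2cc(OC=O)c(O)c(Br)c2)cc(Br)c1O
F3 | step 1 | 1,2-bis[4-(methoxymethoxy)phenyl]ethane | COCOc1ccc(CCc2ccc(OCOC)cc2)cc1
F4 | step 1 | 1,2-bis[3-bromo-4-(methoxymethoxy)phenyl]ethane | COCOc1ccc(CCc2ccc(OCOC)c(Br)c2)cc1Br
F5 | step 2 | 5,5'-(ethane-1,2-diyl)bis(3-bromocyclohexa-3,5-diene-1,2-dione) | O=C1C(=O)C(Br)=CC(CCC2=CC(=O)C(=O)C(Br)=C2)=C1
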